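The tetrahydroisoquinoline nitrogen ring (ring B: C1, N2, C3, C4, C4a, C8a) is cut at C4–C4a and at N2–C1. This exposes an N2–C3–C4 fragment from L-alanine and an ortho-bromo acetophenone whose acetyl carbon is C1 on C8a. In one operation a Negishi coupling of the β-amido alkylzinc iodide forms C4–C4a, and acid then frees N2, which condenses with the C1 ketone to the cyclic imine. The step exploits the ortho placement of C4a and C8a on the benzene ring (ring A) and leaves C3, the only stereocenter carried in, untouched. trans-Selective imine reduction, C5 bromination and a biaryl Negishi coupling complete the synthesis.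

Key step: step 3

Assumption: the C5–C1' biaryl axis carries no descriptor in the target, so the route fixes only (1S,3S); the last step should form both atropo-diastereomers, each of which matches the given structure, and they can be separated if one is wanted.

Numbering: isoquinoline numbering (C1, N2, C3, C4, C4a, C5–C8, C8a) is used for all precursors of ring B; primed numbers refer to the naphthalene.

Step 1
Reactants: 1 tert-butyl N-[(2S)-1-hydroxypropan-2-yl]carbamate (N-Boc-L-alaninol)
Product: 2 tert-butyl N-[(2S)-1-iodopropan-2-yl]carbamate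
Conditions: I2, PPh3, imidazole, CH2Cl2, 0 °C → rt
Reagents that add atoms: iodine, II
Why: Appel-type iodination of the primary alcohol, which does not touch the stereocenter, so the (S) configuration of L-alaninol is kept.

Step 2
Reactants: 3 1-bromo-3,5-dimethoxybenzene
Product: 4 1-(2-bromo-4,6-dimethoxyphenyl)ethan-1-one
Conditions: AcCl, SnCl4, CH2Cl2, 0 °C
Reagents that add atoms: acetyl chloride, CC(Cl)=O
Why: Friedel–Crafts acylation at C2 of 3, para to one methoxy group and ortho to the other, which is the position electrophiles take in 5-substituted 1,3-dimethoxybenzenes, with SnCl4 chosen as a mild Lewis acid so that the methoxy group next to the new ketone is not cleaved.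

Step 3
Reactants: 4 1-(2-bromo-4,6-dimethoxyphenyl)ethan-1-one, 2 tert-butyl N-[(2S)-1-iodopropan-2-yl]carbamate
Product: 7 (3S)-6,8-dimethoxy-1,3-dimethyl-3,4-dihydroisoquinoline, via alkylzinc iodide 5 (not isolated), via keto carbamate 6 (not isolated)
Conditions: Zn dust, I2 (cat.), DMF, rt; then 4, Pd2(dba)3, SPhos, 50 °C; solvent swap, then HCl (4 M in dioxane), rt; aq. NaOH
Reagents that add atoms: none
Why: Zinc inserts into the C–I bond of 2 to give alkylzinc iodide 5, zerovalent palladium adds to the C–Br bond of 4, transmetalation and reductive elimination join C4 to C4a in keto carbamate 6, and HCl then removes the Boc group so that the freed N2 condenses with the C1 ketone to the cyclic imine 7. The closest known reaction types are the Negishi coupling of amino-alcohol-derived β-amido alkylzinc iodides with aryl halides and the cyclodehydration of a δ-amino ketone. The nitrogen ring closes by 6-exo-trig addition of N2 to the carbonyl carbon C1 and loss of water, which leaves the C1=N2 bond inside the ring. No stereocenter is created: C3 is carried in from L-alanine, none of its bonds is made or broken, and it is not acidic in 5, 6 or 7. The step needs coupling to outrun β-elimination of the carbamate from 5 and needs the organozinc to spare the ketone; DMF and the carbamate N–H should stabilize 5, the ortho acetyl group speeds oxidative addition at the only C–Br bond, and an alkylzinc iodide does not add to a hindered aryl ketone.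

Step 4
Reactants: 7 (3S)-6,8-dimethoxy-1,3-dimethyl-3,4-dihydroisoquinoline
Product: 8 (1S,3S)-6,8-dimethoxy-1,3-dimethyl-1,2,3,4-tetrahydroisoquinoline
Conditions: LiAlH4, AlMe3, THF, −78 → 0 °C
Reagents that add atoms: none
Why: Lewis-acid-assisted hydride reduction of the cyclic imine under 1,3-induction from C3: AlMe3 on nitrogen should turn the C3 methyl group pseudoaxial and the hydride should enter axially on that same face, so that the C1 methyl group ends trans to it and C1 becomes (S).

Step 5
Reactants: 8 (1S,3S)-6,8-dimethoxy-1,3-dimethyl-1,2,3,4-tetrahydroisoquinoline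
Product: 9 (1S,3S)-5-bromo-6,8-dimethoxy-1,3-dimethyl-1,2,3,4-tetrahydroisoquinoline
Conditions: Br2 (1.0 equiv), AcOH, rt; aq. NaOH
Reagents that add atoms: bromine, BrBr
Why: Electrophilic aromatic bromination: in acetic acid the amine is held as its ammonium salt and C5, para to the C8 methoxy group and ortho to the C6 methoxy group, should react in preference to C7, which is flanked by two methoxy groups.

Step 6
Reactants: 10 3-methylbut-2-enoyl chloride, 11 diethylamine
Product: 12 N,N-diethyl-3-methylbut-2-enamide
Conditions: 11 (2.2 equiv), CH2Cl2, 0 °C → rt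
Reagents that add atoms: none
Why: Acylation of the secondary amine by the acid chloride (Schotten–Baumann-type amide formation), with the second equivalent of amine taking up HCl.

Step 7
Reactants: 12 N,N-diethyl-3-methylbut-2-enamide, 13 3-bromoanisole
Product: 16 8-methoxy-3-methylnaphthalen-1-ol, via lithium dienolate 14 (not isolated), via 3-methoxybenzyne 15 (not isolated)
Conditions: LiN(iPr)2 (3.5 equiv), THF, −78 °C → rt; aq. NH4Cl
Reagents that add atoms: none
Why: Aryne annulation: LiN(iPr)2 turns 12 into the γ-extended dienolate 14 and 13 into 3-methoxybenzyne 15, the γ-carbon of 14 adds to the aryne carbon meta to the methoxy group, the aryl anion thus formed ortho to OMe acylates itself on the amide carbonyl, and loss of LiNEt2 followed by tautomerization should give the 1-naphthol whose hydroxyl group is peri to the methoxy group.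

Step 8
Reactants: 16 8-methoxy-3-methylnaphthalen-1-ol
Product: 17 1,8-dimethoxy-3-methylnaphthalene
Conditions: NaH, MeI, DMF, 0 °C → rt
Reagents that add atoms: iodomethane, CI
Why: Williamson ether synthesis: the naphtholate formed by NaH is methylated by iodomethane.

Step 9
Reactants: 17 1,8-dimethoxy-3-methylnaphthalene
Product: 18 1-bromo-4,5-dimethoxy-2-methylnaphthalene
Conditions: NBS, MeCN, 0 °C → rt
Reagents that add atoms: N-bromosuccinimide, O=C1CCC(=O)N1Br
Why: Electrophilic aromatic bromination at C4 of 17, the α-position that is para to the C1 methoxy group and ortho to the methyl group and therefore the most activated site of the more electron-rich ring.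

Step 10
Reactants: 18 1-bromo-4,5-dimethoxy-2-methylnaphthalene, 9 (1S,3S)-5-bromo-6,8-dimethoxy-1,3-dimethyl-1,2,3,4-tetrahydroisoquinoline
Product: 21 (1S,3S)-5-(4,5-dimethoxy-2-methylnaphthalen-1-yl)-6,8-dimethoxy-1,3-dimethyl-1,2,3,4-tetrahydroisoquinoline, via aryllithium 19 (not isolated), via arylzinc chloride 20 (not isolated)
Conditions: 18, t-BuLi (2 equiv), THF, −78 °C; ZnCl2, −78 °C → rt; then 9, Pd2(dba)3, RuPhos, THF, 70 °C
Reagents that add atoms: none
Why: Bromine–lithium exchange and transmetalation give arylzinc chloride 20, which should undergo a Negishi coupling with the hindered bromide 9 under a bulky dialkylbiarylphosphine–palladium catalyst of the kind used for tri-ortho-substituted biaryls; the secondary N–H is too weakly acidic to quench the arylzinc, C1 and C3 are untouched, and the new C5–C1' axis forms without control.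

Compound list
1 | tert-butyl N-[(2S)-1-hydroxypropan-2-yl]carbamate (N-Boc-L-alaninol) | C[C@H](NC(=O)OC(C)(C)C)CO | starting material
2 | tert-butyl N-[(2S)-1-iodopropan-2-yl]carbamate | C[C@H](NC(=O)OC(C)(C)C)CI | intermediate
3 | 1-bromo-3,5-dimethoxybenzene | COc1cc(Br)cc(OC)c1 | starting material
4 | 1-(2-bromo-4,6-dimethoxyphenyl)ethan-1-one | CC(=O)c1c(Br)cc(OC)cc1OC | intermediate
5 | [(2S)-2-(tert-butoxycarbonylamino)propyl]zinc iodide (not isolated) | C[C@H](NC(=O)OC(C)(C)C)C[Zn]I | intermediate
6 | tert-butyl N-[(2S)-1-(2-acetyl-3,5-dimethoxyphenyl)propan-2-yl]carbamate (not isolated) | CC(=O)c1c(OC)cc(OC)cc1C[C@H](C)NC(=O)OC(C)(C)C | intermediate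
7 | (3S)-6,8-dimethoxy-1,3-dimethyl-3,4-dihydroisoquinoline | CC1=N[C@@H](C)Cc2cc(OC)cc(OC)c21 | intermediate
8 | (1S,3S)-6,8-dimethoxy-1,3-dimethyl-1,2,3,4-tetrahydroisoquinoline | COc1cc(OC)c2c(c1)C[C@H](C)N[C@H]2C | intermediate
9 | (1S,3S)-5-bromo-6,8-dimethoxy-1,3-dimethyl-1,2,3,4-tetrahydroisoquinoline | COc1cc(OC)c2c(c1Br)C[C@H](C)N[C@H]2C | intermediate
10 | 3-methylbut-2-enoyl chloride | CC(C)=CC(=O)Cl | starting material
11 | diethylamine | CCNCC | starting material
12 | N,N-diethyl-3-methylbut-2-enamide | CCN(CC)C(=O)C=C(C)C | intermediate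
13 | 3-bromoanisole (1-bromo-3-methoxybenzene) | COc1cccc(Br)c1 | starting material
14 | lithium 1-(diethylamino)-3-methylbuta-1,3-dien-1-olate (not isolated) | C=C(C)C=C(O[Li])N(CC)CC | intermediate
15 | 3-methoxybenzyne (not isolated) | COC1=CC=CC#C1 | intermediate
16 | 8-methoxy-3-methylnaphthalen-1-ol | COc1cccc2cc(C)cc(O)c12 | intermediate
17 | 1,8-dimethoxy-3-methylnaphthalene | COc1cccc2cc(C)cc(OC)c12 | intermediate
18 | 1-bromo-4,5-dimethoxy-2-methylnaphthalene | COc1cccc2c(Br)c(C)cc(OC)c12 | intermediate
19 | (4,5-dimethoxy-2-methylnaphthalen-1-yl)lithium (not isolated) | COc1cccc2c([Li])c(C)cc(OC)c12 | intermediate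
20 | (4,5-dimethoxy-2-methylnaphthalen-1-yl)zinc chloride (not isolated) | COc1cccc2c([Zn]Cl)c(C)cc(OC)c12 | intermediate
21 | (1S,3S)-5-(4,5-dimethoxy-2-methylnaphthalen-1-yl)-6,8-dimethoxy-1,3-dimethyl-1,2,3,4-tetrahydroisoquinoline | COc1cc(OC)c2c(c1-c1c(C)cc(OC)c3c(OC)cccc13)C[C@H](C)N[C@H]2C | target

Total step count: 10
Longest linear sequence: 5 steps (steps 6, 7, 8, 9, 10; the isoquinoline branch through steps 2, 3, 4, 5, 10 is equally long)

Steps most likely to fail

Step 3 (key step). What may go wrong is β-elimination or protonolysis of the β-amido alkylzinc iodide before it is captured, together with slow oxidative addition at the hindered, electron-rich aryl bromide. The fallback reverses the polarity and still closes both bonds in one flask. Ketone 4 is first masked as lithium 1-(2-bromo-4,6-dimethoxyphenyl)ethen-1-olate F1 with LiN(SiMe3)2 in THF at −78 °C. Bromine–lithium exchange with t-BuLi then gives lithium 1-(2-lithio-4,6-dimethoxyphenyl)ethen-1-olate F2. Under CuI catalysis F2 opens the commercial cyclic sulfamidate tert-butyl (4S)-4-methyl-1,2,3-oxathiazolidine-3-carboxylate 2,2-dioxide (C[C@H]1COS(=O)(=O)N1C(=O)OC(C)(C)C) at its CH2–O carbon to give N-[(2S)-1-(2-acetyl-3,5-dimethoxyphenyl)propan-2-yl]-N-(tert-butoxycarbonyl)sulfamic acid F3. Aqueous HCl cleaves the N–S bond of F3 to keto carbamate 6, which loses its Boc group and cyclizes as in the main route. This fallback sets out from 4 and comes back at 6 and so at 7.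

Step 10. What may go wrong is slow oxidative addition and reductive elimination at the tri-ortho-substituted axis, binding of the free secondary amine to palladium or zinc, and loss of the arylzinc to protonation or homocoupling. In the fallback, 9 is N-benzylated (BnBr, K2CO3, MeCN, reflux) to (1S,3S)-2-benzyl-5-bromo-6,8-dimethoxy-1,3-dimethyl-1,2,3,4-tetrahydroisoquinoline F4. Bromide 18 is converted (n-BuLi, B(OiPr)3, THF, −78 °C, then aq. HCl) into (4,5-dimethoxy-2-methylnaphthalen-1-yl)boronic acid F5. A Suzuki–Miyaura coupling of F4 and F5 (Pd(OAc)2, SPhos, K3PO4, toluene/water, 100 °C) should give (1S,3S)-2-benzyl-5-(4,5-dimethoxy-2-methylnaphthalen-1-yl)-6,8-dimethoxy-1,3-dimethyl-1,2,3,4-tetrahydroisoquinoline F6, and hydrogenolysis (H2, Pd on carbon, MeOH) removes the benzyl group. This fallback sets out from 9 and 18 and comes back at 21.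

Step 5. What may go wrong is N-bromination of the unprotected amine followed by dehydrobromination to the imine, which would erase the C1 stereocenter, or attack at C7 and double bromination. In the fallback, 8 is acylated (trifluoroacetic anhydride, Et3N, CH2Cl2, 0 °C) to 1-[(1S,3S)-6,8-dimethoxy-1,3-dimethyl-3,4-dihydro-1H-isoquinolin-2-yl]-2,2,2-trifluoroethan-1-one F7, whose nitrogen can no longer be oxidized. Bromination with NBS in MeCN should then give 1-[(1S,3S)-5-bromo-6,8-dimethoxy-1,3-dimethyl-3,4-dihydro-1H-isoquinolin-2-yl]-2,2,2-trifluoroethan-1-one F8, and K2CO3 in MeOH/water removes the trifluoroacetyl group. This fallback sets out from 8 and comes back at 9.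

Further compounds
F1 | step 3 | lithium 1-(2-bromo-4,6-dimethoxyphenyl)ethen-1-olate | C=C(O[Li])c1c(Br)cc(OC)cc1OC
F2 | step 3 | lithium 1-(2-lithio-4,6-dimethoxyphenyl)ethen-1-olate | C=C(O[Li])c1c([Li])cc(OC)cc1OC
F3 | step 3 | N-[(2S)-1-(2-acetyl-3,5-dimethoxyphenyl)propan-2-yl]-N-(tert-butoxycarbonyl)sulfamic acid | CC(=O)c1c(OC)cc(OC)cc1C[C@H](C)N(C(=O)OC(C)(C)C)S(=O)(=O)O
F4 | step 10 | (1S,3S)-2-benzyl-5-bromo-6,8-dimethoxy-1,3-dimethyl-1,2,3,4-tetrahydroisoquinoline | COc1cc(OC)c2c(c1Br)C[C@H](C)N(Cc1ccccc1)[C@H]2C
F5 | step 10 | (4,5-dimethoxy-2-methylnaphthalen-1-yl)boronic acid | COc1cccc2c(B(O)O)c(C)cc(OC)c12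
F6 | step 10 | (1S,3S)-2-benzyl-5-(4,5-dimethoxy-2-methylnaphthalen-1-yl)-6,8-dimethoxy-1,3-dimethyl-1,2,3,4-tetrahydroisoquinoline | COc1cc(OC)c2c(c1-c1c(C)cc(OC)c3c(OC)cccc13)C[C@H](C)N(Cc1ccccc1)[C@H]2C
F7 | step 5 | 1-[(1S,3S)-6,8-dimethoxy-1,3-dimethyl-3,4-dihydro-1H-isoquinolin-2-yl]-2,2,2-trifluoroethan-1-one | COc1cc(OC)c2c(c1)C[C@H](C)N(C(=O)C(F)(F)F)[C@H]2C
F8 | step 5 | 1-[(1S,3S)-5-bromo-6,8-dimethoxy-1,3-dimethyl-3,4-dihydro-1H-isoquinolin-2-yl]-2,2,2-trifluoroethan-1-one | COc1cc(OC)c2c(c1Br)C[C@H](C)N(C(=O)C(F)(F)F)[C@H]2C
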